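**Plan**

- Numbering used here: C1 lactone C=O, C2 ring CH, C3 ring carbon bearing CH2OH, C4 ring O–CH (R), C5 CH2, C6=C7 the Z-alkene, with C7 carrying CH2OH and the homofarnesyl chain (C8 onward).
- Enabling feature: the butenolide ring (O, C1, C2, C3, C4) is a C4 propargylic alcohol with a C2≡C3 triple bond that has taken up a CH2O carbon at C3 and a carboxyl carbon at C2 in a trans sense; the retrosynthesis cuts C3–CH2, C2–C1 and O–C1 in one operation.
- Further cuts: C3–C4 (acetylide plus N-methoxy-N-methylamide), C5–C6 (zinc ester enolate plus Z-alkenyl iodide), C7–C8 (carbomagnesiation of propargyl alcohol by a homofarnesyl Grignard reagent), and the homologating carbon and terminal oxygen added to farnesol.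
- Forward order: farnesol → homofarnesyl bromide → terminal E-allylic oxidation → Z-iodoalkene → ester → amide → ynone → (R)-alkynol → butenolide (the only ring, step 14) → C–Si oxidation → desilylation.
- Stereochemistry: the chain E-alkenes come from farnesol and the E-selective SeO2 oxidation; the C6=C7 geometry comes from chelation-controlled anti-carbomagnesiation and retentive couplings; C4 (R) comes from Ru/(R,R)-TsDPEN transfer hydrogenation and is not touched afterwards.

Key step: step 14

Remark: silanes 5 and 27 are drawn as isopropoxysilanes; any silanol or disiloxane formed from them on work-up should be oxidised to the same alcohol.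

**Route**

Step 1
Reactants: 1 (2E,6E)-farnesol
Product: 2 (2E,6E)-farnesyl bromide
Conditions: PBr3, Et2O, −10 → 0 °C; used crude
Reagents that add atoms: phosphorus tribromide, BrP(Br)Br
Why: Bromination of a primary allylic alcohol with PBr3 at low temperature is the standard entry to farnesyl bromide and should keep the 2E geometry.

Step 2
Reactants: 3 (chloromethyl)isopropoxydimethylsilane
Product: 4 (isopropoxydimethylsilyl)methylmagnesium chloride (THF solution, titrated; used in steps 3 and 14)
Conditions: Mg, BrCH2CH2Br (cat.), THF, reflux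
Reagents that add atoms: magnesium, [Mg]
Why: Grignard formation from the α-silyl alkyl chloride gives the established hydroxymethyl-anion equivalent, the hindered Si–OiPr bond surviving the reagent.

Step 3
Reactants: 2 (2E,6E)-farnesyl bromide; 4 (isopropoxydimethylsilyl)methylmagnesium chloride
Product: 6 (3E,7E)-homofarnesol [(3E,7E)-4,8,12-trimethyltrideca-3,7,11-trien-1-ol], via homofarnesyl silane 5 (not isolated)
Conditions: CuI (5 mol %), THF, −20 → 0 °C; then crude silane, KF, KHCO3, 30% H2O2, THF/MeOH, rt
Reagents that add atoms: hydrogen peroxide, OO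
Why: Copper-catalysed Grignard coupling at the primary (α) carbon of the allylic bromide, which keeps the 2E alkene, followed by Tamao oxidation of the alkyl C–Si bond is a standard one-carbon hydroxymethylation of halides, and basic H2O2 leaves the alkenes alone.

Step 4
Reactants: 6 (3E,7E)-homofarnesol
Product: 7 (3E,7E)-homofarnesyl bromide [(3E,7E)-1-bromo-4,8,12-trimethyltrideca-3,7,11-triene]
Conditions: CBr4, PPh3, CH2Cl2, 0 °C
Reagents that add atoms: carbon tetrabromide, BrC(Br)(Br)Br
Why: Appel bromination of a primary homoallylic alcohol proceeds by SN2 displacement of the oxyphosphonium group without touching the trisubstituted alkenes.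

Step 5
Reactants: 7 (3E,7E)-homofarnesyl bromide
Product: 8 (2E,6E,10E)-13-bromo-2,6,10-trimethyltrideca-2,6,10-trien-1-ol
Conditions: SeO2 (cat.), t-BuOOH, salicylic acid (cat.), CH2Cl2, 0 °C → rt; NaBH4/MeOH work-up at 0 °C to return any enal; unreacted 7 recycled
Reagents that add atoms: selenium dioxide, O=[Se]=O (catalytic oxygen carrier); tert-butyl hydroperoxide, CC(C)(C)OO (stoichiometric oxygen source)
Why: SeO2/t-BuOOH allylic oxidation (ene reaction then [2,3]-sigmatropic shift) is expected to select the E-methyl group of the terminal, least hindered trisubstituted alkene and give the E-allylic alcohol, as with other farnesyl derivatives, while the primary bromide is inert.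

Step 6
Reactants: 8 (2E,6E,10E)-13-bromo-2,6,10-trimethyltrideca-2,6,10-trien-1-ol
Product: 9 TBS ether of 8 [(2E,6E,10E)-13-bromo-1-(tert-butyldimethylsilyloxy)-2,6,10-trimethyltrideca-2,6,10-triene]
Conditions: TBSCl, imidazole, CH2Cl2, rt
Reagents that add atoms: tert-butyldimethylsilyl chloride, CC(C)(C)[Si](C)(C)Cl
Why: Routine silylation of a primary allylic alcohol gives an ether that tolerates the organomagnesium, organozinc, organolithium and fluoride/peroxide steps ahead.

Step 7
Reactants: 9 TBS ether bromide; 10 propargyl alcohol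
Product: 13 (Z)-3-iodo-2-[(3E,7E,11E)-13-(tert-butyldimethylsilyloxy)-4,8,12-trimethyltrideca-3,7,11-trien-1-yl]prop-2-en-1-ol, via Grignard reagent 11 (not isolated), via oxamagnesacycle 12 (not isolated)
Conditions: 9, Mg, THF, 40 °C (→ 11); separately 10 (1.2 equiv), i-PrMgCl (1.2 equiv), THF, 0 °C, then CuI (10 mol %) and 11, 0 °C → rt; I2, THF, −20 → 0 °C
Reagents that add atoms: iodine, II
Why: Copper-catalysed anti-carbomagnesiation of the propargyl alkoxide places the alkyl group on the internal carbon (C7) and magnesium on the terminal carbon (C6) cis to the CH2O group in a five-membered chelate, and iodinolysis with retention gives the Z-iodide with the C6=C7 geometry of the target.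

Step 8
Reactants: 13 (Z)-iodo allylic alcohol
Product: 14 bis-TBS ether of 13
Conditions: TBSCl, imidazole, CH2Cl2, rt
Reagents that add atoms: tert-butyldimethylsilyl chloride, CC(C)(C)[Si](C)(C)Cl
Why: Routine silylation removes the free hydroxyl before the zinc enolate coupling and gives the second spectator silyl ether.

Step 9
Reactants: 14 bis-TBS (Z)-alkenyl iodide; 15 ethyl bromoacetate
Product: 17 ethyl (3Z,7E,11E,15E)-17-(tert-butyldimethylsilyloxy)-4-[(tert-butyldimethylsilyloxy)methyl]-8,12,16-trimethylheptadeca-3,7,11,15-tetraenoate, via Reformatsky reagent 16 (not isolated)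
Conditions: 15, Zn dust, TMSCl (cat.), THF, rt (→ 16); then 14, Pd(PPh3)4 (5 mol %), THF/DMPU, 50 °C
Reagents that add atoms: none
Why: Palladium-catalysed Negishi-type coupling of the Reformatsky reagent with an alkenyl iodide forms C5–C6 with retention of alkene geometry under neutral conditions that should leave the β,γ-alkene in place.

Step 10
Reactants: 17 ethyl ester
Product: 18 N-methoxy-N-methylamide corresponding to 17
Conditions: MeNH(OMe)·HCl, AlMe3, CH2Cl2, 0 °C → rt
Reagents that add atoms: N,O-dimethylhydroxylamine hydrochloride, CNOC.Cl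
Why: Weinreb amidation with the non-basic aluminium amide converts the ester without enolising the doubly activated C5 methylene.

Step 11
Reactants: 18 N-methoxy-N-methylamide; 19 trimethylsilylacetylene
Product: 21 silyl ynone [(5Z,9E,13E,17E)-19-(tert-butyldimethylsilyloxy)-6-[(tert-butyldimethylsilyloxy)methyl]-10,14,18-trimethyl-1-(trimethylsilyl)nonadeca-5,9,13,17-tetraen-1-yn-3-one], via lithium acetylide 20 (not isolated)
Conditions: 19, n-BuLi, THF, −78 °C (→ 20); 18, −78 → −20 °C; cold aq. NH4Cl; rapid filtration through neutral silica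
Reagents that add atoms: none
Why: Acetylide addition to a Weinreb amide stops at the chelated tetrahedral intermediate and releases the ynone only on cold quench, forming C3–C4 without over-addition.

Step 12
Reactants: 21 silyl ynone
Product: 22 (R)-silyl propargylic alcohol [(3R,5Z,9E,13E,17E)-…-1-(trimethylsilyl)nonadeca-5,9,13,17-tetraen-1-yn-3-ol, substituents as in 21]
Conditions: Ru[(R,R)-TsDPEN](p-cymene) (preformed amido complex, 2 mol %), i-PrOH, rt
Reagents that add atoms: none
Why: Noyori asymmetric transfer hydrogenation of an alkynyl ketone delivers hydride through the Ru–H/N–H six-membered transition state, and the (R,R)-ligand is expected, by analogy with simple 1-silylalkyn-3-ones, to set the R carbinol at C4; the base-free catalyst limits enolisation at C5.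

Step 13
Reactants: 22 (R)-silyl propargylic alcohol
Product: 23 (R)-propargylic alcohol [(3R,5Z,9E,13E,17E)-19-(tert-butyldimethylsilyloxy)-6-[(tert-butyldimethylsilyloxy)methyl]-10,14,18-trimethylnonadeca-5,9,13,17-tetraen-1-yn-3-ol]
Conditions: K2CO3, MeOH, 0 °C → rt
Reagents that add atoms: none
Why: Methanolysis of the C(sp)–Si bond is selective for the alkynylsilane and leaves both TBS ethers and the carbinol configuration intact.

Step 14
Reactants: 23 (R)-propargylic alcohol; 4 (isopropoxydimethylsilyl)methylmagnesium chloride; 24 carbon dioxide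
Product: 27 (R)-butenolide bearing the C3 (isopropoxydimethylsilyl)methyl group, bis-TBS ether, via oxamagnesacycle 25 (not isolated), via hydroxy acid 26 (not isolated)
Conditions: 4 (3.5 equiv), CuI (15 mol %), THF, 0 °C → rt; CO2 (1 atm), 0 °C → rt; aq. HCl to pH 3, 0 °C; rapid chromatography on Et3N-deactivated silica
Reagents that add atoms: none
Why: The first equivalent of 4 forms the C4 magnesium alkoxide, and a silylmethylcopper species generated from CuI adds across C2≡C3 with net anti geometry, carbon to C3 and metal to C2, giving after transmetalation the five-membered oxamagnesacycle 25 (O–C4–C3=C2–Mg). Carbon dioxide inserts into the alkenyl C2–Mg bond (C2–C1 bond), and on acidification the C4 hydroxyl, held cis to the carboxyl group in 26, closes the lactone by 5-exo-trig acyl substitution (O–C1 bond). The closest known reaction type is the copper-catalysed anti-carbomagnesiation of propargylic alcohols with alkyl and trimethylsilylmethyl Grignard reagents and carboxylative trapping to butenolides; only the isopropoxy group on silicon is new to the reagent. No stereocentre is formed, and C4 passes through as a non-enolisable alkoxide with its R configuration unchanged. The step needs C3 regiochemistry and anti addition, both secured by chelation of magnesium to the propargylic alkoxide, and chemoselectivity over four trisubstituted alkenes and two silyl ethers, which do not react with Grignard or organocopper reagents; any attack of the alkoxide on Si–OiPr is tolerated because such a siloxane opens on acid work-up.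

Step 15
Reactants: 27 (R)-butenolide silane
Product: 28 (R)-butenolide with C3 hydroxymethyl group, bis-TBS ether
Conditions: KF, KHCO3, 30% H2O2, THF/MeOH, 0 °C → rt; Na2S2O3, then pH 4 buffer work-up
Reagents that add atoms: hydrogen peroxide, OO
Why: Tamao oxidation of the alkoxysilane proceeds by peroxide attack on fluoride-activated silicon and 1,2-shift of the allylic carbon to oxygen, conditions that spare isolated alkenes and TBS ethers; any opened hydroxy carboxylate re-closes on the mildly acidic work-up.

Step 16
Reactants: 28 bis-TBS hydroxymethyl butenolide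
Product: 29 Hippolide F
Conditions: HF·pyridine, pyridine, THF, 0 °C → rt
Reagents that add atoms: none
Why: Buffered acidic fluoride removes both primary allylic TBS ethers without the basic conditions that could deprotonate C4 of the butenolide, so the R configuration is kept.

**Compound list**

1 | (2E,6E)-farnesol | CC(C)=CCC/C(C)=C/CC/C(C)=C/CO | starting material
2 | (2E,6E)-farnesyl bromide | CC(C)=CCC/C(C)=C/CC/C(C)=C/CBr | intermediate
3 | (chloromethyl)isopropoxydimethylsilane | CC(C)O[Si](C)(C)CCl | starting material
4 | (isopropoxydimethylsilyl)methylmagnesium chloride | CC(C)O[Si](C)(C)C[Mg]Cl | intermediate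
5 | isopropoxydimethyl[(3E,7E)-4,8,12-trimethyltrideca-3,7,11-trien-1-yl]silane (homofarnesyl silane) | CC(C)=CCC/C(C)=C/CC/C(C)=C/CC[Si](C)(C)OC(C)C | intermediate (not isolated)
6 | (3E,7E)-homofarnesol | CC(C)=CCC/C(C)=C/CC/C(C)=C/CCO | intermediate
7 | (3E,7E)-homofarnesyl bromide | CC(C)=CCC/C(C)=C/CC/C(C)=C/CCBr | intermediate
8 | (2E,6E,10E)-13-bromo-2,6,10-trimethyltrideca-2,6,10-trien-1-ol | C/C(=C\CC/C(C)=C/CC/C(C)=C/CCBr)CO | intermediate
9 | TBS ether of 8 | C/C(=C\CC/C(C)=C/CC/C(C)=C/CCBr)CO[Si](C)(C)C(C)(C)C | intermediate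
10 | propargyl alcohol | C#CCO | starting material
11 | Grignard reagent from 9 | C/C(=C\CC/C(C)=C/CC/C(C)=C/CC[Mg]Br)CO[Si](C)(C)C(C)(C)C | intermediate (not isolated)
12 | 4-substituted 2,5-dihydro-1,2-oxamagnesole (alkenylmagnesium alkoxide chelate) | C/C(=C\CC/C(C)=C/CC/C(C)=C/CCC1=C[Mg]OC1)CO[Si](C)(C)C(C)(C)C | intermediate (not isolated)
13 | (Z)-3-iodo-2-[(3E,7E,11E)-13-(TBS-oxy)-4,8,12-trimethyltrideca-3,7,11-trien-1-yl]prop-2-en-1-ol | C/C(=C\CC/C(C)=C/CC/C(C)=C/CC/C(=C/I)CO)CO[Si](C)(C)C(C)(C)C | intermediate
14 | bis-TBS ether of 13 | C/C(=C\CC/C(C)=C/CC/C(C)=C/CC/C(=C/I)CO[Si](C)(C)C(C)(C)C)CO[Si](C)(C)C(C)(C)C | intermediate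
15 | ethyl bromoacetate | CCOC(=O)CBr | starting material
16 | bromo(2-ethoxy-2-oxoethyl)zinc (Reformatsky reagent) | CCOC(=O)C[Zn]Br | intermediate (not isolated)
17 | ethyl (3Z,7E,11E,15E)-17-(TBS-oxy)-4-[(TBS-oxy)methyl]-8,12,16-trimethylheptadeca-3,7,11,15-tetraenoate | C/C(=C\CC/C(C)=C/CC/C(C)=C/CC/C(=C/CC(=O)OCC)CO[Si](C)(C)C(C)(C)C)CO[Si](C)(C)C(C)(C)C | intermediate
18 | N-methoxy-N-methylamide of the acid of 17 | C/C(=C\CC/C(C)=C/CC/C(C)=C/CC/C(=C/CC(=O)N(C)OC)CO[Si](C)(C)C(C)(C)C)CO[Si](C)(C)C(C)(C)C | intermediate
19 | trimethylsilylacetylene | C#C[Si](C)(C)C | starting material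
20 | lithium (trimethylsilyl)acetylide | [Li]C#C[Si](C)(C)C | intermediate (not isolated)
21 | silyl ynone (C4 ketone, C2≡C3–SiMe3) | C/C(=C\CC/C(C)=C/CC/C(C)=C/CC/C(=C/CC(=O)C#C[Si](C)(C)C)CO[Si](C)(C)C(C)(C)C)CO[Si](C)(C)C(C)(C)C | intermediate
22 | (R)-silyl propargylic alcohol | C/C(=C\CC/C(C)=C/CC/C(C)=C/CC/C(=C/C[C@@H](O)C#C[Si](C)(C)C)CO[Si](C)(C)C(C)(C)C)CO[Si](C)(C)C(C)(C)C | intermediate
23 | (R)-propargylic alcohol with terminal alkyne, bis-TBS ether | C/C(=C\CC/C(C)=C/CC/C(C)=C/CC/C(=C/C[C@@H](O)C#C)CO[Si](C)(C)C(C)(C)C)CO[Si](C)(C)C(C)(C)C | intermediate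
24 | carbon dioxide | O=C=O | starting material
25 | oxamagnesacycle from 23 (C2–Mg–O–C4 chelate, C3 silylmethyl) | C/C(=C\CC/C(C)=C/CC/C(C)=C/CC/C(=C/C[C@H]1O[Mg]C=C1C[Si](C)(C)OC(C)C)CO[Si](C)(C)C(C)(C)C)CO[Si](C)(C)C(C)(C)C | intermediate (not isolated)
26 | (2E,4R)-4-hydroxy-3-[(isopropoxydimethylsilyl)methyl]alk-2-enoic acid (magnesium salt before acidification) | C/C(=C\CC/C(C)=C/CC/C(C)=C/CC/C(=C/C[C@@H](O)/C(C[Si](C)(C)OC(C)C)=C\C(=O)O)CO[Si](C)(C)C(C)(C)C)CO[Si](C)(C)C(C)(C)C | intermediate (not isolated)
27 | (R)-butenolide with C3 (isopropoxydimethylsilyl)methyl group, bis-TBS ether | C/C(=C\CC/C(C)=C/CC/C(C)=C/CC/C(=C/C[C@H]1OC(=O)C=C1C[Si](C)(C)OC(C)C)CO[Si](C)(C)C(C)(C)C)CO[Si](C)(C)C(C)(C)C | intermediate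
28 | (R)-butenolide with C3 hydroxymethyl group, bis-TBS ether | C/C(=C\CC/C(C)=C/CC/C(C)=C/CC/C(=C/C[C@H]1OC(=O)C=C1CO)CO[Si](C)(C)C(C)(C)C)CO[Si](C)(C)C(C)(C)C | intermediate
29 | Hippolide F | C/C(=C\CC/C(C)=C/CC/C(C)=C/CC/C(=C/C[C@H]1OC(=O)C=C1CO)CO)CO | target

**Step count and risks**

Total step count: 16. Longest linear sequence: 15 steps (steps 1 and 3–16 from farnesol); step 2 is a one-step side branch that supplies reagent 4 for steps 3 and 14.

Steps most likely to fail:

1. Step 14. The silylmethyl group may transfer too slowly from copper, so that acetylide formation and protonolysis outrun carbomagnesiation, or the chelated alkenylmagnesium may take up CO2 poorly. The fallback reverses the order of the two C–C bond formations and uses conjugate addition in place of carbomagnesiation. It sets out from 23: double deprotonation (n-BuLi, THF, −78 °C) and carboxylation should give the hydroxy ynoic acid F1, which TMSCHN2 (toluene/MeOH) converts to the methyl ester F2. Copper-mediated syn-addition of 4 (CuBr·SMe2, THF, −78 → −40 °C) then places the silylmethyl group on C3 and hydrogen on C2 cis to it, so that in the hydroxy enoate F3 the ester is cis to the C4 oxygen and lactonises on mildly acidic work-up. The route is rejoined at 27.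

2. Step 15. Fluoride may cleave the C–Si bond toward the lactone dienolate (protodesilylation to a C3-methyl butenolide), or lactone opening and C4 epimerisation under the basic peroxide may outpace the silicon-to-oxygen shift. The fallback oxidises silicon before the carbonyl is in place. It sets out from 23: the carbomagnesiation of step 14 is quenched with iodine instead of CO2 to give the (E)-iodoalkene F4, whose unconjugated allylsilane should undergo Tamao oxidation (KF, KHCO3, H2O2, THF/MeOH) to the iodo diol F5. Palladium-catalysed cyclocarbonylation (PdCl2(PPh3)2, CO 1 atm, K2CO3, THF, 50 °C) then closes the lactone through the C4 hydroxyl, which is cis to the acylpalladium, and the route is rejoined at 28.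

3. Step 12. The C6=C7 double bond may migrate into conjugation through enolisation of the doubly activated C5 methylene, with loss of material and of enantiopurity. The fallback avoids the ketone and sets C4 in a C–C bond-forming step. It sets out from 17: DIBAL-H (CH2Cl2, −78 °C) should give the aldehyde F6, which is used at once in a catalytic enantioselective alkynylation with 19 (Me2Zn, the ProPhenol ligand antipode that delivers the R carbinol, toluene, 0 °C). The route is rejoined at 22, and steps 10–12 are bypassed.

**Further compounds**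

F1 | step 14 | (R)-4-hydroxy-alk-2-ynoic acid from carboxylation of 23 | C/C(=C\CC/C(C)=C/CC/C(C)=C/CC/C(=C/C[C@@H](O)C#CC(=O)O)CO[Si](C)(C)C(C)(C)C)CO[Si](C)(C)C(C)(C)C
F2 | step 14 | methyl ester of F1 | C/C(=C\CC/C(C)=C/CC/C(C)=C/CC/C(=C/C[C@@H](O)C#CC(=O)OC)CO[Si](C)(C)C(C)(C)C)CO[Si](C)(C)C(C)(C)C
F3 | step 14 | methyl (2E,4R)-4-hydroxy-3-[(isopropoxydimethylsilyl)methyl]alk-2-enoate | C/C(=C\CC/C(C)=C/CC/C(C)=C/CC/C(=C/C[C@@H](O)/C(C[Si](C)(C)OC(C)C)=C\C(=O)OC)CO[Si](C)(C)C(C)(C)C)CO[Si](C)(C)C(C)(C)C
F4 | step 15 | (E)-C2-iodoalkene with C3 silylmethyl group and free C4 hydroxyl | C/C(=C\CC/C(C)=C/CC/C(C)=C/CC/C(=C/C[C@@H](O)/C(C[Si](C)(C)OC(C)C)=C\I)CO[Si](C)(C)C(C)(C)C)CO[Si](C)(C)C(C)(C)C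
F5 | step 15 | (Z)-iodo diol (C3 hydroxymethyl, C4 hydroxyl) | C/C(=C\CC/C(C)=C/CC/C(C)=C/CC/C(=C/C[C@@H](O)/C(CO)=C\I)CO[Si](C)(C)C(C)(C)C)CO[Si](C)(C)C(C)(C)C
F6 | step 12 | (3Z)-β,γ-unsaturated aldehyde from 17 | C/C(=C\CC/C(C)=C/CC/C(C)=C/CC/C(=C/CC=O)CO[Si](C)(C)C(C)(C)C)CO[Si](C)(C)C(C)(C)C
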